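## Structural features

The target is a dihydrochalcone, a 3-(4-hydroxyphenyl)-1-arylpropan-1-one. Its acyl-bearing ring A is fused through C4a and C8a to a 2,2-dimethyl-2H-pyran (O1, C2 with two methyl groups, C3=C4), so ring A and the pyran form a 2H-chromene; ring B is the para-hydroxyphenyl group at the far end of the three-carbon chain. Ring A is pentasubstituted and keeps one hydrogen, at C5: C4a carries C4, C6 the propanoyl chain, C7 a free hydroxyl hydrogen-bonded to the ketone, C8 a 3-methylbut-2-enyl (prenyl) group and C8a the pyran oxygen. There is no stereocentre, and each olefin is either in a ring or ends in two identical methyl groups, so no configuration or olefin geometry has to be set. The fragile parts are the prenyl olefin next to the C7 hydroxyl (acid closes it to a dihydropyran, electrophiles add to it), the electron-rich C3=C4 styrene bond (acid, oxidants, hydrogenation) and the two phenols; strong acids, hydrogenolysis and halogen electrophiles are therefore kept out of the late steps. The real difficulty is regiochemical: four different substituents must stand in one fixed order on a resorcinol core, with the prenyl group exactly between the two oxygens, and substitution on resorcinol gives this only as mixtures. The key step uses the fact that the oxygen-bearing C8a and the carbon-bearing C4a are neighbours: ring A is closed through C5–C6 and C4a–C8a from a diene that supplies C6, C7, C8 (with its prenyl group) and C8a, and an ynone that supplies C5, C4a and, as an enoyl arm on C4a, the carbons C4, C3, C2 and both methyl groups.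

## Logic of the disconnections

**23 to 22.** The O–Si bond on ring B is cut last. The ring B phenol must be masked while its ethyl chain is an organomagnesium reagent. The last step is then one fluoride desilylation without acid. The silyl ether must survive Grignard formation and the oxidation.

**22 to 21, then to 17 and 20 (from 19, from 18).** After the ketone is taken back to the carbinol, the bond between the C6 carbonyl carbon and its α-methylene is cut. Friedel–Crafts or Fries acylation of ring A would need acids that destroy the prenyl group and the chromene; an aldehyde at C6 accepts the carbon nucleophile under basic conditions. This divides the molecule into a ring A aldehyde and a two-carbon ring B fragment that comes from 18 in one step. The free C7 hydroxyl of 17 consumes one equivalent of 20, and the oxidation of 21 must take only the benzylic carbinol.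

**17 to 16.** The C6–CHO bond is cut. In 16, C6 is the only free position ortho to the hydroxyl (C8 is occupied) and is also para to O1, so a magnesium phenoxide can deliver formaldehyde there without acid. The step needs the free phenol and anhydrous conditions.

**16 to 12 through 15, 14 and 13.** The C3=C4 bond is traced back to the C4 ketone by dehydration and hydride reduction, with O7 carried as a silyl ether. The silyl group stops a para phenoxide from deactivating the ketone toward hydride, and during the acid step it keeps both oxygens next to the prenyl group capped so that the prenyl cannot cyclise. A direct hydride reduction of the enone carbonyl of 11 with closure through an ortho-quinone methide would be shorter, but two free phenols in the presence of hydride invite over-reduction through quinone methides, so the protected sequence is preferred. The dehydration must run with very little acid.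

**12 to 11.** The O1–C2 bond is cut, which opens the pyranone to a 2-hydroxyaryl β,β-dimethyl enone. The forward oxa-Michael addition needs only a trace of base; the second hydroxyl cannot reach the enone.

**11 to 5 and 8 (through 9 and 10).** The C5–C6 and C4a–C8a bonds are cut, which takes ring A apart completely. The prenyl group, both oxygens and the enoyl arm are then in place before the ring exists, so no substitution on an arene is needed for them. The forward cycloaddition must be regioselective (enoyl group ortho to the ketal-derived oxygen) and must use the alkyne, not the enone.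

**5 to 4 to 3, then to 1 and 2.** The two O–Si bonds are cut, then the bond between the future C8 and the prenyl methylene. The prenyl group is thus introduced by enolate alkylation of a β-keto ester, where only one carbon can react. Mono-alkylation must be controlled, and 5 must be kept from moisture.

**8 to 7 to 6.** The bond between the future C4 and C4a (carbonyl carbon to alkyne) is cut after the ketone is taken back to the carbinol. An ethynyl Grignard reagent adds 1,2 to 6, and the doubly activated carbinol 7 is oxidised under neutral conditions. Compound 8 is volatile and is handled in solution.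

## Other disconnections considered

**Alternative 1:** The cut removes both methyl groups from C2 and opens the O1–C2 bond, which leads back to the natural coumarin osthole A1 (7-methoxy-8-(3-methylbut-2-enyl)chromen-2-one).
- **Forward key step:** two equivalents of a methyl Grignard reagent would add to the lactone carbonyl of A1 to give the ring-opened Z-allylic diol A2 (2-[(1Z)-3-hydroxy-3-methylbut-1-enyl]-5-methoxy-6-(3-methylbut-2-enyl)phenol). Mild acid would then ionise the tertiary allylic alcohol and let the phenol oxygen close the pyran, giving 7-methoxy-2,2-dimethyl-8-(3-methylbut-2-enyl)-2H-chromene A3.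
- **In its favour:** A1 can be bought and already holds ring A with O7, the C8 prenyl group, O1 and the C4a–C4–C3 chain in place. The chromene would be reached in one or two steps with no regiochemical question. On step economy and on certainty of the substitution pattern it is better than the chosen plan, which needs eleven steps to reach the comparable chromene 16.
- **Against it:** O7 arrives as a methyl ether, while the target has a free phenol. Cleaving an aryl methyl ether beside a prenyl group and a chromene excludes boron and aluminium halides and leaves hot thiolate or similar nucleophilic conditions. Only after that demethylation, which would turn A3 into 16, could the phenoxide-directed formylation be used, so the last five steps would be the same as here.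
- **Comparison:** the acid closure of A2 meets the same prenyl-next-to-phenol hazard as step 10, so the two plans are equal on that point. The alternative is shorter and equal in regiocontrol; it loses on the harsh demethylation and on dependence on a natural product supply.

**Alternative 2:** The cut goes through C4–C4a and O1–C2, so the pyran is unravelled to a 1,1-dimethylpropargyl ether on the oxygen that becomes O1, in the fully assembled dihydrochalcone A4 (3-[4-(tert-butyldimethylsilyloxy)phenyl]-1-[2-hydroxy-4-(2-methylbut-3-yn-2-yloxy)-3-(3-methylbut-2-enyl)phenyl]propan-1-one).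
- **Forward key step:** heating A4 would start an aromatic propargyl Claisen rearrangement to the only free ortho carbon (the future C4a; the other ortho position is blocked by the prenyl group). A 1,5-hydrogen shift and oxa-6π electrocyclisation would follow, giving the ring B silyl ether A5, which is the same compound as 22.
- **In its favour:** the chromene appears one step before the target at the right oxidation level, so the reduction, dehydration, formylation, Grignard and oxidation steps of the chosen route have no counterpart. The regiochemistry of the pyran is forced by the prenyl group and no acid is used. On these points it is better.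
- **Against it:** A4 presupposes a dihydrochalcone with the 2,4-dihydroxy-3-prenyl pattern, which is the real problem of the target. Etherifying a phenol flanked by a prenyl group with a tertiary propargylic electrophile is sterically demanding. The cascade needs roughly 150–200 °C, where a [3,3] shift to the prenyl-bearing carbon, with Cope-type follow-up, can divert material.
- **Comparison:** equal in regiochemical certainty for the pyran and better in step count after ring A, but it does not say how ring A is assembled, which the chosen cycloaddition does.

**Alternative 3:** The cut goes through C4a–C5 and C6–C7. The diene 5 is kept, but the dienophile is the saturated-chain ynone A6 (5-[4-(tert-butyldimethylsilyloxy)phenyl]pent-1-yn-3-one). The ketene acetal carbon then becomes C7, the prenylated carbon C8, the silyloxy carbon C8a and the methylene terminus C4a.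
- **Forward key step:** cycloaddition and aromatisation as in step 6 would give the dihydrochalcone A7 (3-[4-(tert-butyldimethylsilyloxy)phenyl]-1-[2,4-dihydroxy-3-(3-methylbut-2-enyl)phenyl]propan-1-one), the phenol from which A4 would be made.
- **In its favour:** reaction type and regiochemical logic are the same as in the chosen key step, so the two are equal in mechanistic risk. A6 has no second unsaturated site, which makes it the simpler dienophile. The C6 acylation sequence (steps 12 to 15) disappears, and the ring B phenol is carried from the start.
- **Against it:** the pyran must then be built onto O1 and C4a of the finished arene, either through A4 and the cascade of Alternative 2 or by amine-mediated condensation with 6 through a vinyl ortho-quinone methide. Both act on an acyl-deactivated ring at an oxygen flanked by the prenyl group, although only C4a is open, so the regiochemistry is again forced.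
- **Comparison:** on step economy this alternative is clearly better (about nine steps in all against sixteen). The chosen plan has C4, C3, C2 and the methyl groups bonded to C4a before ring A exists, so the pyran closes by a simple oxa-Michael addition; it pays for this with redox adjustment at C4 and a separate acylation at C6.

Key step: step 6

**Remarks on the chemistry.**
- The atom mapping of 5, 8 and 11 was checked against the target (alkyne carbons become C5 and C4a; diene carbons become C6, C7, C8 and C8a); the structures are consistent and none is changed.
- Compounds 3, 7, 9, 14 and 21 each carry one stereocentre that is destroyed later, so they are handled as racemates. The enol ether geometry of 4 and the ketene acetal geometry of 5 are without consequence.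
- Design choices: 5 is used crude and in slight excess, 8 is handled as a solution, and the temporary ring A protecting group is triisopropylsilyl.

## Route

Step 1
Reactants: 1 methyl acetoacetate (methyl 3-oxobutanoate); 2 1-bromo-3-methylbut-2-ene
Product: 3 methyl 2-acetyl-5-methylhex-4-enoate (racemic)
Conditions: K2CO3, acetone, reflux (1 in excess)
Reagents that add atoms: none
Why: SN2 C-alkylation of the stabilised acetoacetate enolate by a primary allylic bromide; the excess of 1 suppresses double alkylation and is removed by distillation.

Step 2
Reactants: 3 methyl 2-acetyl-5-methylhex-4-enoate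
Product: 4 methyl 5-methyl-2-[1-(trimethylsilyloxy)ethylidene]hex-4-enoate (E/Z mixture)
Conditions: Me3SiCl, Et3N, toluene, rt
Reagents that add atoms: chlorotrimethylsilane, C[Si](C)(C)Cl
Why: O-silylation of the β-keto ester enol with amine base gives the β-silyloxy enoate, the usual first stage of 1,3-bis(silyloxy)diene synthesis; the olefin geometry is lost in step 3.

Step 3
Reactants: 4 methyl 5-methyl-2-[1-(trimethylsilyloxy)ethylidene]hex-4-enoate
Product: 5 1-methoxy-2-(3-methylbut-2-enyl)-1,3-bis(trimethylsilyloxy)buta-1,3-diene
Conditions: LiN(iPr)2, THF, −78 °C; Me3SiCl, −78 °C to rt; filtered under argon, used crude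
Reagents that add atoms: chlorotrimethylsilane, C[Si](C)(C)Cl
Why: γ-Deprotonation of the vinylogous ester gives a lithium dienolate that is silylated on the ester oxygen, a standard ketene acetal formation; either acetal geometry serves because that carbon becomes part of the arene.

Step 4
Reactants: 6 3-methylbut-2-enal
Product: 7 5-methylhex-4-en-1-yn-3-ol (racemic)
Conditions: HC≡CMgBr, THF, 0 °C; then H2O
Reagents that add atoms: ethynylmagnesium bromide, C#C[Mg]Br
Why: 1,2-Grignard addition of the acetylide to the unhindered aldehyde carbonyl; the new stereocentre is racemic and is removed in step 5.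

Step 5
Reactants: 7 5-methylhex-4-en-1-yn-3-ol
Product: 8 5-methylhex-4-en-1-yn-3-one
Conditions: MnO2 (activated, excess), CH2Cl2, rt; filtered, kept as a cold solution
Reagents that add atoms: none
Why: MnO2 oxidation of a carbinol that is both allylic and propargylic is fast and neutral, so the base- and nucleophile-sensitive terminal ynone is not exposed to harsher reagents.

Step 6
Reactants: 5 1-methoxy-2-(3-methylbut-2-enyl)-1,3-bis(trimethylsilyloxy)buta-1,3-diene; 8 5-methylhex-4-en-1-yn-3-one
Product: 11 1-[2,4-dihydroxy-3-(3-methylbut-2-enyl)phenyl]-3-methylbut-2-en-1-one, via silyl ketal cycloadduct 9 (not isolated), via mono-trimethylsilyl resorcinol ether 10 (not isolated)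
Conditions: toluene, 0 °C to 50 °C (5 in slight excess); then 10% aq. citric acid, THF, rt
Reagents that add atoms: none
Why: In this normal-demand Diels–Alder reaction the HOMO of the trioxygenated diene 5 has its largest coefficient at the unsubstituted methylene terminus and the LUMO of 8 at the terminal alkyne carbon, so these carbons bond first (C5–C6) in an asynchronous or stepwise Michael-type event and the ketene acetal carbon then closes onto the carbonyl-bearing alkyne carbon (C4a–C8a). Ring A is thus closed as an all-carbon six-membered ring by an intermolecular [4+2] union of four diene carbons and two alkyne carbons, giving the cyclohexa-1,4-diene 9. The mixed methyl silyl ketal carbon of 9 expels methoxytrimethylsilane to a cyclohexadienone that tautomerises to the phenol 10, and dilute citric acid removes the remaining trimethylsilyl group to give 11. The closest known reaction type is the cycloaddition of 1-alkoxy-1,3-bis(silyloxy)butadienes to acetylenic ketones and esters with aromatisation to resorcinols. The regiochemistry needed, enoyl group ortho to the ketal-derived hydroxyl and prenyl between the two oxygens, is secured by the donor–acceptor polarity of the two partners and by the prenyl group sitting on the central diene carbon. Chemoselectivity for the alkyne is secured by the absence of a Lewis acid, which leaves the ketone carbonyl unactivated, and by the two β-methyl groups that shield the enone double bond. The only stereocentre formed, the ketal carbon of 9, is racemic and is erased on aromatisation, so no stereocontrol is required.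

Step 7
Reactants: 11 1-[2,4-dihydroxy-3-(3-methylbut-2-enyl)phenyl]-3-methylbut-2-en-1-one
Product: 12 7-hydroxy-2,2-dimethyl-8-(3-methylbut-2-enyl)-2,3-dihydro-4H-chromen-4-one
Conditions: K2CO3 (0.2 equiv), MeOH, rt
Reagents that add atoms: none
Why: 6-endo-trig oxa-Michael addition of the phenoxide ortho to the carbonyl onto the β,β-dimethyl enone closes the pyranone (O1–C2); the gem-dimethyl group favours the closed form and the other hydroxyl cannot reach the enone.

Step 8
Reactants: 12 7-hydroxy-2,2-dimethyl-8-(3-methylbut-2-enyl)-2,3-dihydro-4H-chromen-4-one
Product: 13 2,2-dimethyl-8-(3-methylbut-2-enyl)-7-[tri(propan-2-yl)silyloxy]-2,3-dihydro-4H-chromen-4-one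
Conditions: iPr3SiCl, imidazole, DMF, rt
Reagents that add atoms: chlorotri(propan-2-yl)silane, CC(C)[Si](Cl)(C(C)C)C(C)C
Why: Silylation of the only hydroxyl; the bulky triisopropylsilyl ether is chosen because a silyl ether para to a ketone is labile to alkoxide, and it must last through steps 9 and 10.

Step 9
Reactants: 13 2,2-dimethyl-8-(3-methylbut-2-enyl)-7-[tri(propan-2-yl)silyloxy]-2,3-dihydro-4H-chromen-4-one
Product: 14 2,2-dimethyl-8-(3-methylbut-2-enyl)-7-[tri(propan-2-yl)silyloxy]-3,4-dihydro-2H-chromen-4-ol (racemic)
Conditions: NaBH4, THF–MeOH, 0 °C to rt
Reagents that add atoms: none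
Why: Borohydride 1,2-reduction of the aryl ketone, which is not deactivated by a phenoxide once O7 is silylated; the new C4 stereocentre is racemic and is removed in step 10.

Step 10
Reactants: 14 2,2-dimethyl-8-(3-methylbut-2-enyl)-7-[tri(propan-2-yl)silyloxy]-3,4-dihydro-2H-chromen-4-ol
Product: 15 [2,2-dimethyl-8-(3-methylbut-2-enyl)-2H-chromen-7-yl]oxy-tri(propan-2-yl)silane
Conditions: p-TsOH·H2O (2 mol%), toluene, 60 °C
Reagents that add atoms: none
Why: E1 dehydration through a benzylic cation stabilised by O1 (ortho) and O7 (para) needs only a trace of acid; with O1 in the ring and O7 silylated, the prenyl group has no free hydroxyl to cyclise onto.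

Step 11
Reactants: 15 [2,2-dimethyl-8-(3-methylbut-2-enyl)-2H-chromen-7-yl]oxy-tri(propan-2-yl)silane
Product: 16 2,2-dimethyl-8-(3-methylbut-2-enyl)-2H-chromen-7-ol
Conditions: Bu4NF, THF, 0 °C
Reagents that add atoms: none
Why: Fluoride cleaves the aryl silyl ether through the strong Si–F bond under non-acidic conditions that leave both olefins untouched; the air-sensitive phenol is used at once.

Step 12
Reactants: 16 2,2-dimethyl-8-(3-methylbut-2-enyl)-2H-chromen-7-ol
Product: 17 7-hydroxy-2,2-dimethyl-8-(3-methylbut-2-enyl)-2H-chromene-6-carbaldehyde
Conditions: MgCl2, Et3N, (CH2O)n, MeCN, reflux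
Reagents that add atoms: paraformaldehyde (source of formaldehyde), C=O
Why: In this Casnati–Skattebøl ortho-formylation the magnesium phenoxide delivers coordinated formaldehyde to the ortho carbon, and the resulting benzylic alkoxide passes hydride to a second formaldehyde; C6 is the only free ortho position because C8 carries the prenyl group, and no acid is involved.

Step 13
Reactants: 18 4-(2-bromoethyl)phenol
Product: 19 [4-(2-bromoethyl)phenoxy]-tert-butyl-dimethylsilane
Conditions: tert-BuMe2SiCl, imidazole, CH2Cl2, rt
Reagents that add atoms: tert-butylchlorodimethylsilane, CC(C)(C)[Si](C)(C)Cl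
Why: Phenol silylation under weakly basic conditions removes the acidic proton that would quench the Grignard reagent; imidazole is too weak a base to trigger displacement of bromide by the phenoxide.

Step 14
Reactants: 17 7-hydroxy-2,2-dimethyl-8-(3-methylbut-2-enyl)-2H-chromene-6-carbaldehyde; 19 [4-(2-bromoethyl)phenoxy]-tert-butyl-dimethylsilane
Product: 21 3-[4-(tert-butyldimethylsilyloxy)phenyl]-1-[7-hydroxy-2,2-dimethyl-8-(3-methylbut-2-enyl)-2H-chromen-6-yl]propan-1-ol (racemic), via arylethylmagnesium bromide 20 (not isolated)
Conditions: 19, Mg, THF, rt to 40 °C; then 17 (0.4 equiv relative to 20), THF, 0 °C to rt; pH 7 buffer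
Reagents that add atoms: none
Why: Grignard addition to a salicylaldehyde: the first equivalent of 20 deprotonates the phenol and the second adds to the magnesium-chelated aldehyde; the carbinol stereocentre is racemic and is removed in step 15.

Step 15
Reactants: 21 3-[4-(tert-butyldimethylsilyloxy)phenyl]-1-[7-hydroxy-2,2-dimethyl-8-(3-methylbut-2-enyl)-2H-chromen-6-yl]propan-1-ol
Product: 22 3-[4-(tert-butyldimethylsilyloxy)phenyl]-1-[7-hydroxy-2,2-dimethyl-8-(3-methylbut-2-enyl)-2H-chromen-6-yl]propan-1-one
Conditions: MnO2 (activated, excess), CH2Cl2, rt
Reagents that add atoms: none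
Why: MnO2 oxidises the electron-rich benzylic carbinol selectively under neutral conditions; the product is a hydrogen-bonded 2-hydroxyaryl ketone, and the isolated olefins and the silyl ether are inert.

Step 16
Reactants: 22 3-[4-(tert-butyldimethylsilyloxy)phenyl]-1-[7-hydroxy-2,2-dimethyl-8-(3-methylbut-2-enyl)-2H-chromen-6-yl]propan-1-one
Product: 23 3-(4-hydroxyphenyl)-1-[7-hydroxy-2,2-dimethyl-8-(3-methylbut-2-enyl)-2H-chromen-6-yl]propan-1-one (CNP0163015.0)
Conditions: Bu4NF, THF, 0 °C; then aq. NH4Cl
Reagents that add atoms: none
Why: Fluoride desilylation of the ring B aryl silyl ether releases the second phenol without acid, so the prenyl group beside the C7 hydroxyl and the chromene olefin are not endangered.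

## Compound list

1 | methyl acetoacetate (methyl 3-oxobutanoate) | CC(=O)CC(=O)OC | starting material
2 | 1-bromo-3-methylbut-2-ene | CC(C)=CCBr | starting material
3 | methyl 2-acetyl-5-methylhex-4-enoate (racemic) | COC(=O)C(CC=C(C)C)C(C)=O | intermediate
4 | methyl 5-methyl-2-[1-(trimethylsilyloxy)ethylidene]hex-4-enoate (E/Z mixture) | COC(=O)C(CC=C(C)C)=C(C)O[Si](C)(C)C | intermediate
5 | 1-methoxy-2-(3-methylbut-2-enyl)-1,3-bis(trimethylsilyloxy)buta-1,3-diene (either ketene acetal geometry) | C=C(O[Si](C)(C)C)/C(CC=C(C)C)=C(/OC)O[Si](C)(C)C | intermediate
6 | 3-methylbut-2-enal | CC(C)=CC=O | starting material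
7 | 5-methylhex-4-en-1-yn-3-ol (racemic) | C#CC(O)C=C(C)C | intermediate
8 | 5-methylhex-4-en-1-yn-3-one | C#CC(=O)C=C(C)C | intermediate
9 | 1-[6-methoxy-5-(3-methylbut-2-enyl)-4,6-bis(trimethylsilyloxy)cyclohexa-1,4-dien-1-yl]-3-methylbut-2-en-1-one (racemic, not isolated) | COC1(O[Si](C)(C)C)C(CC=C(C)C)=C(O[Si](C)(C)C)CC=C1C(=O)C=C(C)C | intermediate
10 | 1-[2-hydroxy-3-(3-methylbut-2-enyl)-4-(trimethylsilyloxy)phenyl]-3-methylbut-2-en-1-one (not isolated) | CC(C)=CCc1c(O[Si](C)(C)C)ccc(C(=O)C=C(C)C)c1O | intermediate
11 | 1-[2,4-dihydroxy-3-(3-methylbut-2-enyl)phenyl]-3-methylbut-2-en-1-one | CC(C)=CCc1c(O)ccc(C(=O)C=C(C)C)c1O | intermediate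
12 | 7-hydroxy-2,2-dimethyl-8-(3-methylbut-2-enyl)-2,3-dihydro-4H-chromen-4-one | CC(C)=CCc1c(O)ccc2c1OC(C)(C)CC2=O | intermediate
13 | 2,2-dimethyl-8-(3-methylbut-2-enyl)-7-[tri(propan-2-yl)silyloxy]-2,3-dihydro-4H-chromen-4-one | CC(C)=CCc1c(O[Si](C(C)C)(C(C)C)C(C)C)ccc2c1OC(C)(C)CC2=O | intermediate
14 | 2,2-dimethyl-8-(3-methylbut-2-enyl)-7-[tri(propan-2-yl)silyloxy]-3,4-dihydro-2H-chromen-4-ol (racemic) | CC(C)=CCc1c(O[Si](C(C)C)(C(C)C)C(C)C)ccc2c1OC(C)(C)CC2O | intermediate
15 | [2,2-dimethyl-8-(3-methylbut-2-enyl)-2H-chromen-7-yl]oxy-tri(propan-2-yl)silane | CC(C)=CCc1c(O[Si](C(C)C)(C(C)C)C(C)C)ccc2c1OC(C)(C)C=C2 | intermediate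
16 | 2,2-dimethyl-8-(3-methylbut-2-enyl)-2H-chromen-7-ol | CC(C)=CCc1c(O)ccc2c1OC(C)(C)C=C2 | intermediate
17 | 7-hydroxy-2,2-dimethyl-8-(3-methylbut-2-enyl)-2H-chromene-6-carbaldehyde | CC(C)=CCc1c(O)c(C=O)cc2c1OC(C)(C)C=C2 | intermediate
18 | 4-(2-bromoethyl)phenol | Oc1ccc(CCBr)cc1 | starting material
19 | [4-(2-bromoethyl)phenoxy]-tert-butyl-dimethylsilane | CC(C)(C)[Si](C)(C)Oc1ccc(CCBr)cc1 | intermediate
20 | {2-[4-(tert-butyldimethylsilyloxy)phenyl]ethyl}magnesium bromide (not isolated) | CC(C)(C)[Si](C)(C)Oc1ccc(CC[Mg]Br)cc1 | intermediate
21 | 3-[4-(tert-butyldimethylsilyloxy)phenyl]-1-[7-hydroxy-2,2-dimethyl-8-(3-methylbut-2-enyl)-2H-chromen-6-yl]propan-1-ol (racemic) | CC(C)=CCc1c(O)c(C(O)CCc2ccc(O[Si](C)(C)C(C)(C)C)cc2)cc2c1OC(C)(C)C=C2 | intermediate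
22 | 3-[4-(tert-butyldimethylsilyloxy)phenyl]-1-[7-hydroxy-2,2-dimethyl-8-(3-methylbut-2-enyl)-2H-chromen-6-yl]propan-1-one | CC(C)=CCc1c(O)c(C(=O)CCc2ccc(O[Si](C)(C)C(C)(C)C)cc2)cc2c1OC(C)(C)C=C2 | intermediate
23 | 3-(4-hydroxyphenyl)-1-[7-hydroxy-2,2-dimethyl-8-(3-methylbut-2-enyl)-2H-chromen-6-yl]propan-1-one | CC(C)=CCc1c(O)c(C(=O)CCc2ccc(O)cc2)cc2c1OC(C)(C)C=C2 | target

## Step count and least certain steps

Total: 16 steps. Longest linear sequence: 13 steps (steps 1–3, 6–12 and 14–16); steps 4–5 and step 13 are side branches.

**Step 6 (key step).** Three things may go wrong. The ketal carbon of 9 may lose trimethylsilanol in place of methoxytrimethylsilane, which would leave the C8a oxygen methylated. The first bond may form without ring closure, giving open-chain Michael adducts. The ynone may polymerise before it meets the diene. Fallback, which takes ring A from the aromatic pool and gives up the de novo regiocontrol: it sets out from 2. Commercial 1-(2,4-dihydroxyphenyl)ethanone F1 would be C-prenylated with 2 in aqueous KOH at 0 °C, and 1-[2,4-dihydroxy-3-(3-methylbut-2-enyl)phenyl]ethanone F2 would be separated from its 5-prenyl and O-prenyl isomers. Kabbe condensation of F2 with acetone and pyrrolidine in ethanol at reflux would build the enone 11 in the flask and close it, so the route is rejoined at 12.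

**Step 10.** Acid may add across the prenyl olefin or dimerise the electron-rich chromene, and premature desilylation would open the way to closure of the prenyl group onto O7. Fallback without any acid: it sets out from 13. Enolisation with KN(SiMe3)2 in THF at −78 °C and trapping with N-phenylbis(trifluoromethanesulfonimide) would give the enol triflate 2,2-dimethyl-8-(3-methylbut-2-enyl)-7-[tri(propan-2-yl)silyloxy]-2H-chromen-4-yl trifluoromethanesulfonate F3. Reduction with Pd(OAc)2, PPh3, HCO2H and Bu3N in DMF at 60 °C would replace the triflate by hydrogen, and the route is rejoined at 15.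

**Step 12.** The intermediate ortho-hydroxybenzyl alkoxide may condense with a second phenol before hydride transfer (diarylmethane formation), or conversion may stall on this hindered, oxidation-prone phenol. Fallback, which forms the C6–carbon bond directly with the whole side chain: it sets out from 16 and 19. The Grignard reagent 20 would be formylated with DMF to 3-[4-(tert-butyldimethylsilyloxy)phenyl]propanal F4. Phenol 16 would be converted with EtMgBr into bromomagnesium 2,2-dimethyl-8-(3-methylbut-2-enyl)-2H-chromen-7-olate F5. Ortho-specific hydroxyalkylation of F5 with F4 in toluene at rt, through the same chelated transition state, would give 21 directly. The route is rejoined at 21 and 17 is bypassed.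

**Step 15.** Oxidation of a hindered, hydrogen-bonded carbinol on a solid oxidant may be slow, so that phenol oxidation, oxidative coupling or dehydration to an ortho-quinone methide compete. Fallback without a metal oxidant: it sets out from 17. After the addition of 20 as in step 14, the chelated magnesium alkoxide would not be worked up but treated in the same flask with an excess of benzaldehyde. Hydride transfer from the carbinol carbon to the aldehyde (magnesium Oppenauer oxidation, the redox event already used inside step 12) would give 22 after work-up. No new compound is made, and the route is rejoined at 22.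

## Further compounds

F1 | step 6 | 1-(2,4-dihydroxyphenyl)ethanone | CC(=O)c1ccc(O)cc1O
F2 | step 6 | 1-[2,4-dihydroxy-3-(3-methylbut-2-enyl)phenyl]ethanone | CC(=O)c1ccc(O)c(CC=C(C)C)c1O
F3 | step 10 | 2,2-dimethyl-8-(3-methylbut-2-enyl)-7-[tri(propan-2-yl)silyloxy]-2H-chromen-4-yl trifluoromethanesulfonate | CC(C)=CCc1c(O[Si](C(C)C)(C(C)C)C(C)C)ccc2c1OC(C)(C)C=C2OS(=O)(=O)C(F)(F)F
F4 | step 12 | 3-[4-(tert-butyldimethylsilyloxy)phenyl]propanal | CC(C)(C)[Si](C)(C)Oc1ccc(CCC=O)cc1
F5 | step 12 | bromomagnesium 2,2-dimethyl-8-(3-methylbut-2-enyl)-2H-chromen-7-olate | CC(C)=CCc1c(O[Mg]Br)ccc2c1OC(C)(C)C=C2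
F0 | step 15 | none | none
A1 | alternative 1 | osthole, 7-methoxy-8-(3-methylbut-2-enyl)chromen-2-one | COc1ccc2c(c1CC=C(C)C)OC(=O)C=C2
A2 | alternative 1 | 2-[(1Z)-3-hydroxy-3-methylbut-1-enyl]-5-methoxy-6-(3-methylbut-2-enyl)phenol | COc1ccc(/C=C\C(C)(C)O)c(O)c1CC=C(C)C
A3 | alternative 1 | 7-methoxy-2,2-dimethyl-8-(3-methylbut-2-enyl)-2H-chromene | COc1ccc2c(c1CC=C(C)C)OC(C)(C)C=C2
A4 | alternative 2 | 3-[4-(tert-butyldimethylsilyloxy)phenyl]-1-[2-hydroxy-4-(2-methylbut-3-yn-2-yloxy)-3-(3-methylbut-2-enyl)phenyl]propan-1-one | C#CC(C)(C)Oc1ccc(C(=O)CCc2ccc(O[Si](C)(C)C(C)(C)C)cc2)c(O)c1CC=C(C)C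
A5 | alternative 2 | 3-[4-(tert-butyldimethylsilyloxy)phenyl]-1-[7-hydroxy-2,2-dimethyl-8-(3-methylbut-2-enyl)-2H-chromen-6-yl]propan-1-one | CC(C)=CCc1c(O)c(C(=O)CCc2ccc(O[Si](C)(C)C(C)(C)C)cc2)cc2c1OC(C)(C)C=C2
A6 | alternative 3 | 5-[4-(tert-butyldimethylsilyloxy)phenyl]pent-1-yn-3-one | C#CC(=O)CCc1ccc(O[Si](C)(C)C(C)(C)C)cc1
A7 | alternative 3 | 3-[4-(tert-butyldimethylsilyloxy)phenyl]-1-[2,4-dihydroxy-3-(3-methylbut-2-enyl)phenyl]propan-1-one | CC(C)=CCc1c(O)ccc(C(=O)CCc2ccc(O[Si](C)(C)C(C)(C)C)cc2)c1O
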